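**Retrosynthetic overview**
- The only ring, the 2,3-dihydro-4H-pyran-4-one, is closed last by 6-endo-dig oxa-Michael addition of a β-hydroxy ynone.
- The ynone comes from a β-silyloxy Weinreb amide and 1-propynylmagnesium bromide.
- The C23 side chain is joined by copper-catalysed sp3–sp3 coupling of oleyl Grignard (the Z-alkene is bought in) with a C8 ω-bromo β-silyloxy ester.
- The single stereocentre is set by a ketoreductase (NADPH-dependent alcohol dehydrogenase) on ethyl 8-bromo-3-oxooctanoate, made from 6-bromohexanoyl chloride and Meldrum's acid.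

Assumption: the target stereocentre is (R) (ring O > ring CH2 > side chain > H), and an (R)-selective ketoreductase for the step 3 substrate is picked by screening a commercial enzyme panel.

**Route**

Step 1
Reactants: 1 6-bromohexanoyl chloride; 2 Meldrum's acid (2,2-dimethyl-1,3-dioxane-4,6-dione)
Product: 3 5-(6-bromo-1-hydroxyhexylidene)-2,2-dimethyl-1,3-dioxane-4,6-dione (enol form of the acyl Meldrum's acid)
Conditions: pyridine (2.2 equiv), CH2Cl2, 0 °C → rt, 2 h; cold 1 M HCl wash, used crude
Reagents that add atoms: none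
Why: Oikawa–Yonemitsu C-acylation of the very acidic Meldrum's acid by the acid chloride gives the hydrogen-bonded enol, and the primary bromide does not react with pyridine in this short, cold reaction.

Step 2
Reactants: 3 5-(6-bromo-1-hydroxyhexylidene)-2,2-dimethyl-1,3-dioxane-4,6-dione
Product: 5 ethyl 8-bromo-3-oxooctanoate, via acylketene 4 (not isolated)
Conditions: EtOH, reflux, 3 h
Reagents that add atoms: ethanol, CCO
Why: Thermal fragmentation of the acyl Meldrum's acid loses acetone and CO2 to give an acylketene that ethanol traps as the β-keto ester (Oikawa–Yonemitsu β-keto ester synthesis).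

Step 3
Reactants: 5 ethyl 8-bromo-3-oxooctanoate
Product: 6 ethyl (3R)-8-bromo-3-hydroxyoctanoate
Conditions: (R)-selective ketoreductase (KRED, NADPH-dependent alcohol dehydrogenase), NADP+ (cat.), iPrOH (15 vol %), KH2PO4/K2HPO4 buffer pH 7.0, MgSO4 (2 mM), 30 °C, 24 h
Reagents that add atoms: none
Why: Enzymatic asymmetric ketone reduction by a ketoreductase delivers hydride from NADPH (recycled by isopropanol) to one face of the ketone in the chiral active site, setting the (R) carbinol in typically >99% ee at neutral pH that spares the ester and the bromide.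

Step 4
Reactants: 6 ethyl (3R)-8-bromo-3-hydroxyoctanoate
Product: 7 ethyl (3R)-8-bromo-3-[(tert-butyldimethylsilyl)oxy]octanoate
Conditions: TBSOTf (1.2 equiv), 2,6-lutidine (2 equiv), CH2Cl2, −78 → 0 °C
Reagents that add atoms: tert-butyldimethylsilyl triflate, CC(C)(C)[Si](C)(C)OS(=O)(=O)C(F)(F)F
Why: Silyl ether protection of the secondary alcohol with a hindered, non-nucleophilic base, which cannot alkylate at the primary bromide and does not touch the stereocentre.

Step 5
Reactants: 7 ethyl (3R)-8-bromo-3-[(tert-butyldimethylsilyl)oxy]octanoate; 8 oleyl bromide [(9Z)-1-bromooctadec-9-ene]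
Product: 10 ethyl (3R,17Z)-3-[(tert-butyldimethylsilyl)oxy]hexacos-17-enoate, via oleylmagnesium bromide 9 (not isolated)
Conditions: 8, Mg, THF, 40 °C; then added over 1 h to 7, Li2CuCl4 (3 mol %), NMP (4 equiv), THF, 0 °C → rt; aq. NH4Cl
Reagents that add atoms: none
Why: Kochi-type copper-catalysed sp3–sp3 Grignard cross-coupling (Li2CuCl4 is reduced in situ to the active monovalent copper species) displaces the primary bromide faster than the Grignard reagent attacks the ethyl ester when NMP is present, and the remote Z-alkene and stereocentre are not involved.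

Step 6
Reactants: 10 ethyl (3R,17Z)-3-[(tert-butyldimethylsilyl)oxy]hexacos-17-enoate
Product: 11 (3R,17Z)-3-[(tert-butyldimethylsilyl)oxy]-N-methoxy-N-methylhexacos-17-enamide
Conditions: MeNH(OMe)·HCl (1.5 equiv), iPrMgCl (3 equiv), THF, −20 → 0 °C; aq. NH4Cl
Reagents that add atoms: N,O-dimethylhydroxylamine hydrochloride, CNOC.Cl
Why: Weinreb amide formation by aminolysis of the ester with the chloromagnesium amide made in situ, run cold so that the β-silyloxy group is not eliminated.

Step 7
Reactants: 11 (3R,17Z)-3-[(tert-butyldimethylsilyl)oxy]-N-methoxy-N-methylhexacos-17-enamide; 12 1-propynylmagnesium bromide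
Product: 14 (6R,20Z)-6-[(tert-butyldimethylsilyl)oxy]nonacos-20-en-2-yn-4-one, via magnesium hemiaminal chelate 13 (not isolated)
Conditions: 12 (2 equiv, 0.5 M in THF), THF, 0 °C, 1 h; aq. NH4Cl
Reagents that add atoms: none
Why: Weinreb ketone synthesis, in which the stable five-membered magnesium chelate 13 blocks a second addition and collapses to the ynone only on work-up.

Step 8
Reactants: 14 (6R,20Z)-6-[(tert-butyldimethylsilyl)oxy]nonacos-20-en-2-yn-4-one
Product: 15 (6R,20Z)-6-hydroxynonacos-20-en-2-yn-4-one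
Conditions: 48% aq. HF, MeCN/CH2Cl2 (3:1), 0 °C → rt; aq. NaHCO3
Reagents that add atoms: none
Why: Acidic fluoride desilylation cleaves the Si–O bond without base, so the β-hydroxy ynone suffers neither retro-aldol nor E1cB elimination, and any early ring closure gives the same final product.

Step 9
Reactants: 15 (6R,20Z)-6-hydroxynonacos-20-en-2-yn-4-one
Product: 16 (2R)-6-methyl-2-[(14Z)-tricos-14-en-1-yl]-2,3-dihydro-4H-pyran-4-one
Conditions: Ph3PAuNTf2 (5 mol %, monovalent gold), CH2Cl2, rt, dark
Reagents that add atoms: none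
Why: Carbophilic gold activation of the ynone lets the β-hydroxyl add to the alkyne β-carbon in a 6-endo-dig intramolecular oxa-Michael hydroalkoxylation, an isomerisation that closes the ring without breaking the C–O bond at the stereocentre, so the (R) configuration from step 3 is kept.

**Compound list**

1 | 6-bromohexanoyl chloride | BrCCCCCC(=O)Cl | starting material
2 | Meldrum's acid (2,2-dimethyl-1,3-dioxane-4,6-dione) | CC1(C)OC(=O)CC(=O)O1 | starting material
3 | 5-(6-bromo-1-hydroxyhexylidene)-2,2-dimethyl-1,3-dioxane-4,6-dione | BrCCCCCC(O)=C1C(=O)OC(C)(C)OC1=O | intermediate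
4 | 8-bromooct-1-ene-1,3-dione (acylketene) | BrCCCCCC(=O)C=C=O | intermediate
5 | ethyl 8-bromo-3-oxooctanoate | BrCCCCCC(=O)CC(=O)OCC | intermediate
6 | ethyl (3R)-8-bromo-3-hydroxyoctanoate | BrCCCCC[C@@H](O)CC(=O)OCC | intermediate
7 | ethyl (3R)-8-bromo-3-[(tert-butyldimethylsilyl)oxy]octanoate | BrCCCCC[C@@H](O[Si](C)(C)C(C)(C)C)CC(=O)OCC | intermediate
8 | oleyl bromide, (9Z)-1-bromooctadec-9-ene | CCCCCCCC/C=C\CCCCCCCCBr | starting material
9 | oleylmagnesium bromide, (9Z)-octadec-9-enylmagnesium bromide | CCCCCCCC/C=C\CCCCCCCC[Mg]Br | intermediate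
10 | ethyl (3R,17Z)-3-[(tert-butyldimethylsilyl)oxy]hexacos-17-enoate | CCCCCCCC/C=C\CCCCCCCCCCCCC[C@@H](O[Si](C)(C)C(C)(C)C)CC(=O)OCC | intermediate
11 | (3R,17Z)-3-[(tert-butyldimethylsilyl)oxy]-N-methoxy-N-methylhexacos-17-enamide | CCCCCCCC/C=C\CCCCCCCCCCCCC[C@@H](O[Si](C)(C)C(C)(C)C)CC(=O)N(C)OC | intermediate
12 | 1-propynylmagnesium bromide | CC#C[Mg]Br | starting material
13 | bromomagnesium alkoxide of the tetrahedral adduct of 11 and 12 (magnesium hemiaminal chelate, both epimers at the new carbon) | CCCCCCCC/C=C\CCCCCCCCCCCCC[C@@H](O[Si](C)(C)C(C)(C)C)CC(O[Mg]Br)(C#CC)N(C)OC | intermediate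
14 | (6R,20Z)-6-[(tert-butyldimethylsilyl)oxy]nonacos-20-en-2-yn-4-one | CCCCCCCC/C=C\CCCCCCCCCCCCC[C@@H](O[Si](C)(C)C(C)(C)C)CC(=O)C#CC | intermediate
15 | (6R,20Z)-6-hydroxynonacos-20-en-2-yn-4-one | CCCCCCCC/C=C\CCCCCCCCCCCCC[C@@H](O)CC(=O)C#CC | intermediate
16 | (2R)-6-methyl-2-[(14Z)-tricos-14-en-1-yl]-2,3-dihydro-4H-pyran-4-one | CCCCCCCC/C=C\CCCCCCCCCCCCC[C@@H]1CC(=O)C=C(C)O1 | target

**Totals**

Total step count: 9. Longest linear sequence: 9 steps (1 → 16); compound 8 enters in step 5 through its Grignard reagent made in the same operation.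

**Steps most likely to fail, with fallbacks**

Step 5 (coupling next to an ester). The Grignard reagent may attack or enolise the β-silyloxy ester, or homocouple. The fallback makes no C–C coupling: the full chain is bought and the ketoreductase works on the full-length keto ester. It sets out from Meldrum's acid 2 and comes back at compound 10. The new bought partner nervonic acid F1 [(15Z)-tetracos-15-enoic acid, achiral] C-acylates 2 (DCC, DMAP, CH2Cl2, 0 °C → rt) to give 5-[(15Z)-1-hydroxytetracos-15-en-1-ylidene]-2,2-dimethyl-1,3-dioxane-4,6-dione F2. Refluxing EtOH converts this into ethyl (17Z)-3-oxohexacos-17-enoate F3. An (R)-selective ketoreductase (NADP+, iPrOH, KH2PO4/K2HPO4 buffer pH 7 with 2 wt % nonionic surfactant TPGS-750-M to disperse the waxy substrate, 35 °C) reduces it to ethyl (3R,17Z)-3-hydroxyhexacos-17-enoate F4. TBSOTf/2,6-lutidine then gives 10. This is kept as the fallback, not the main route, because the very lipophilic C26 substrate makes the enzymatic step less certain.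

Step 8 (desilylation of a β-silyloxy ynone). The ynone may eliminate or add nucleophiles during deprotection. The fallback removes the silyl group before the ynone exists. It sets out from compound 11 and comes back at compound 15. Aqueous HF in MeCN/CH2Cl2 converts 11 into (3R,17Z)-3-hydroxy-N-methoxy-N-methylhexacos-17-enamide F5. Three equivalents of 12 in THF at 0 °C (the first forms the magnesium alkoxide) then give 15 directly after NH4Cl work-up, so 14 is never made.

Step 9 (gold-catalysed ring closure). The catalyst may hydrate the alkyne or stall. The fallback closes the ring by cyclodehydration of a δ-hydroxy β-diketone in place of an ynone. It sets out from compound 11 and comes back at compound 16. Claisen-type acylation of the lithium enolate of acetone (LiN(iPr)2, acetone, THF, −78 °C, 2.5 equiv) with 11 gives (6R,20Z)-6-[(tert-butyldimethylsilyl)oxy]nonacos-20-ene-2,4-dione F6. Aqueous HF in MeCN gives (6R,20Z)-6-hydroxynonacos-20-ene-2,4-dione F7. Catalytic TsOH in CH2Cl2 at rt then forms the hemiketal at the acetyl carbonyl and loses water to give 16.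

**Further compounds**

F1 | step 5 | nervonic acid, (15Z)-tetracos-15-enoic acid (bought) | CCCCCCCC/C=C\CCCCCCCCCCCCCC(=O)O
F2 | step 5 | 5-[(15Z)-1-hydroxytetracos-15-en-1-ylidene]-2,2-dimethyl-1,3-dioxane-4,6-dione | CCCCCCCC/C=C\CCCCCCCCCCCCCC(O)=C1C(=O)OC(C)(C)OC1=O
F3 | step 5 | ethyl (17Z)-3-oxohexacos-17-enoate | CCCCCCCC/C=C\CCCCCCCCCCCCCC(=O)CC(=O)OCC
F4 | step 5 | ethyl (3R,17Z)-3-hydroxyhexacos-17-enoate | CCCCCCCC/C=C\CCCCCCCCCCCCC[C@@H](O)CC(=O)OCC
F5 | step 8 | (3R,17Z)-3-hydroxy-N-methoxy-N-methylhexacos-17-enamide | CCCCCCCC/C=C\CCCCCCCCCCCCC[C@@H](O)CC(=O)N(C)OC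
F6 | step 9 | (6R,20Z)-6-[(tert-butyldimethylsilyl)oxy]nonacos-20-ene-2,4-dione | CCCCCCCC/C=C\CCCCCCCCCCCCC[C@@H](O[Si](C)(C)C(C)(C)C)CC(=O)CC(C)=O
F7 | step 9 | (6R,20Z)-6-hydroxynonacos-20-ene-2,4-dione | CCCCCCCC/C=C\CCCCCCCCCCCCC[C@@H](O)CC(=O)CC(C)=O
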